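(The earlier runs and the new flask stem from a simulated flask for substances that don't exist.)

In this flask the solid reagent charged is less than the two substrates charged together, 0.632 M against 1.58 M, and you can count that difference in turnovers.

in all of them: solid reagent 0.632 M; catalyst 0.79 mM; added ligand 3.5 mM

| flask | left-handed substrate | right-handed substrate | remark | time |
|---|---|---|---|---|
| larch | 0.40 M | 0.40 M | run made earlier |  |
| alder | 1.6 M | 1.6 M | run made earlier |  |
| flask | 0.79 M | 0.79 M |  | 4.0 h |

| run | time / h | left-handed product / % | right-handed product / % |
|---|---|---|---|
| larch | 0.200 | 10.9 | 9.9 |
| larch | 0.667 | 23.1 | 23.4 |
| larch | 1.00 | 27.5 | 27.0 |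
| larch | 1.50 | 31.3 | 30.7 |
| larch | 2.50 | 34.7 | 34.9 |
| alder | 0.200 | 7.4 | 6.5 |
| alder | 0.333 | 8.5 | 8.6 |
| alder | 0.667 | 9.5 | 9.3 |
| alder | 1.33 | 9.7 | 10.2 |
| alder | 2.50 | 10.1 | 9.8 |

(readings scatter by 0.5 percentage points)

- catalyst is single-handed; left-handed substrate and right-handed substrate are mirror images of each other, charged as a racemate, each of them at the stated concentration
- solid, in amounts per volume of the solution: solid reagent
- the earlier runs were read with a standard deviation of 0.5 percentage points
- at the start none of the solid reagent is in solution
- an excess is below zero if the other one leads

1. excess of left-handed product over right-handed product in the product at 5.0 min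
2. excess of left-handed product over right-handed product in the product at 4.0 h
3. part of the left-handed substrate and right-handed substrate charged together that has reacted at 4.0 h

Solve two extreme versions of the flask. If the substrates never ran short, the flask would stop after 800 turnovers per catalyst charged, when the solid reagent had gone into product. If the solid reagent never ran short, it would stop after 2000 turnovers, with conversion complete. The smaller count stands, so the solid reagent is the limiting reagent, and the ceiling, meaning the solid reagent charged over the substrates charged together, is 40.0%. The alder readings support one solid reagent per product: at 2.50 h the two products read 19.9% together, against a ceiling of 19.7% for that run.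

The real flask could still fall short of its ceiling for lack of time. But larch, with less substrate than this flask, had turned 88.1% of its solid reagent into product by 2.50 h, and this flask runs longer. So you commit to the ceiling for conversion at 4.0 h. Turnovers say nothing of handedness, and the first pair of larch readings leans left by 1 percentage point, against a scatter of 0.5 points per reading.

The forecast gives an excess of 4% at 5.0 min, an excess of 0% at 4.0 h and a conversion of 40%, calling the lean “a small early excess that later disappears”.

The flask gives an excess of 14.1% at 5.0 min, an excess of 0% at 4.0 h and a conversion of 40.0%.

    coupling partner + catalyst + left-handed substrate → catalyst + left-handed product (k = 4.30 L² mol⁻² s⁻¹)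
    coupling partner + catalyst + right-handed substrate → catalyst + right-handed product (k = 2.20 L² mol⁻² s⁻¹)
    left-handed product ⇌ right-handed product (k = 0.00400 s⁻¹)
    solid reagent ⇌ coupling partner, rate k4*(cs4 - [coupling partner]) while solid is left; crystals form when [coupling partner] > cs4 (solubility = 0.610 M, k = 0.00750 s⁻¹)
    catalyst + added ligand ⇌ idle complex, settled at all times (K = 900 L mol⁻¹)

That conversion sits on the ceiling of 40.0%. A neighbour with 0.25 M of solid reagent has a ceiling of 15.8% and reached 15.8%. In this flask the left-handed product turns into right-handed product with a half-life of 2.9 min by the forward step alone, short against 4.0 h, and the product excess there stands at 0%.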